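**Retrosynthetic overview**

- The target is a single ring A, a furan-2(5H)-one (O1, C2 lactone carbonyl, C3, C4 enol carbon, C5), with the 13-methyltetradecanoyl group on C3 and the (S)-hydroxymethyl carbon C5. The last step only removes a silyl ether from the side-chain oxygen.
- Key disconnection: bonds O1–C5 and C3–C4 of ring A are made in one pot as a formal (3+2) annulation. The three-atom unit O1–C2–C3 comes from 15-methyl-3-oxohexadecanoic acid (an O,C-dinucleophile). The two-atom unit C5–C4 comes from an (R)-2-triflyloxy glycerate ester (a 1,2-bis-electrophile). Carboxylate SN2 with inversion is followed by Lacey–Dieckmann closure; ring A is the only ring and is formed there.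
- Enabling feature: C3 of ring A lies between the C2 lactone carbonyl, the enolised C4 and the exocyclic acyl carbonyl, so O1–C2–C3 is the carboxylate plus active methylene of a β-keto acid. C5 is an sp3 CH–O carbon bonded directly to C4, i.e. the α-carbon of a glyceric ester, available from the chiral pool with a leaving group in place of O1.
- Fragment 1: 13-methyltetradecanoic acid, homologated by a Masamune–Brooks reaction and freed by hydrogenolysis. Fragment 2: methyl (R)-2,2-dimethyl-1,3-dioxolane-4-carboxylate, by acetonide hydrolysis, primary silylation and triflation.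

Key step: step 6

Remark: 3-acyltetronic acids are tautomeric; they are written here in the 4-hydroxy enol form of the target SMILES, and 13-methyltetradecanoic acid is taken as a purchasable iso-fatty acid.

**Route**

Step 1
Reactants: 1 13-methyltetradecanoic acid; 2 mono-benzyl malonate
Product: 5 benzyl 15-methyl-3-oxohexadecanoate, via acyl imidazolide 3 (not isolated), via acylmalonic half-ester 4 (not isolated)
Conditions: CDI, THF, rt; then 2, MgCl2, Et3N, MeCN, rt to 40 °C; 1 M HCl work-up
Reagents that add atoms: none
Why: In this Masamune–Brooks decarboxylative Claisen condensation the acyl imidazolide 3 C-acylates the magnesium enolate of the malonic half-ester and the acylmalonate 4 loses CO2 to give the β-keto ester, a routine homologation of fatty acids that creates no stereocentre.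

Step 2
Reactants: 5 benzyl 15-methyl-3-oxohexadecanoate
Product: 6 15-methyl-3-oxohexadecanoic acid
Conditions: H2 (1 atm), 10% Pd/C, EtOAc, rt; filter, concentrate below 25 °C, use at once
Reagents that add atoms: none
Why: Catalytic hydrogenolysis of the benzyl ester runs at room temperature under neutral conditions, so the β-keto acid should be released without the heat or base that would trigger decarboxylation.

Step 3
Reactants: 7 methyl (R)-2,2-dimethyl-1,3-dioxolane-4-carboxylate
Product: 8 methyl (R)-2,3-dihydroxypropanoate
Conditions: AcOH/H2O (4:1), rt; evaporate with toluene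
Reagents that add atoms: none
Why: Acid-catalysed acetal hydrolysis removes the isopropylidene group while the methyl ester and the C2 stereocentre, none of whose bonds is broken, stay untouched.

Step 4
Reactants: 8 methyl (R)-2,3-dihydroxypropanoate
Product: 9 methyl (R)-3-[(tert-butyldimethylsilyl)oxy]-2-hydroxypropanoate
Conditions: TBSCl (1.05 equiv), imidazole, CH2Cl2, -20 to 0 °C
Reagents that add atoms: tert-butyldimethylsilyl chloride (TBSCl), CC(C)(C)[Si](C)(C)Cl
Why: In this sterically controlled monosilylation the bulky silyl chloride should react with the primary hydroxyl much faster than with the hindered, electron-poor α-hydroxyl, and the stereocentre is not involved.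

Step 5
Reactants: 9 methyl (R)-3-[(tert-butyldimethylsilyl)oxy]-2-hydroxypropanoate
Product: 10 methyl (R)-3-[(tert-butyldimethylsilyl)oxy]-2-{[(trifluoromethyl)sulfonyl]oxy}propanoate
Conditions: Tf2O, 2,6-lutidine, CH2Cl2, -78 to -40 °C; cold work-up, use at once
Reagents that add atoms: trifluoromethanesulfonic anhydride (Tf2O), O=S(=O)(OS(=O)(=O)C(F)(F)F)C(F)(F)F
Why: O-Sulfonylation of the secondary alcohol with a hindered pyridine base at low temperature occurs at oxygen only, so the (R) configuration is retained and the α-carbon becomes a strongly activated SN2 electrophile.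

Step 6
Reactants: 6 15-methyl-3-oxohexadecanoic acid; 10 methyl (R)-3-[(tert-butyldimethylsilyl)oxy]-2-{[(trifluoromethyl)sulfonyl]oxy}propanoate
Product: 13 (S)-5-{[(tert-butyldimethylsilyl)oxy]methyl}-4-hydroxy-3-(13-methyltetradecanoyl)furan-2(5H)-one, via potassium carboxylate 11 (not isolated), via acyloxy ester 12 (not isolated)
Conditions: KOt-Bu (1.0 equiv), 18-crown-6 (cat.), THF, -20 °C; 10, -20 to 0 °C; then KOt-Bu (1.3 equiv), 0 °C to rt; 1 M HCl work-up
Reagents that add atoms: none
Why: The first equivalent of KOt-Bu converts 6 into carboxylate 11, whose oxygen displaces the triflate of 10 by SN2 at the ester α-carbon to form the O1–C5 bond of ester 12; the second portion of base then deprotonates the doubly activated CH2 between the ketone and the new ester carbonyl, and this enolate attacks the methyl ester carbonyl and expels methoxide, forming the C3–C4 bond and ring A. The closest known reaction types are the alkylation of carboxylate salts by α-triflyloxy esters and the Lacey–Dieckmann cyclisation of α-(β-ketoacyloxy) esters to 3-acyltetronic acids, run here in one pot as a formal (3+2) annulation of an O–C–C dinucleophile with a C–C bis-electrophile. Ring A closes in the 5-exo-trig mode, an acyl substitution at the ester carbonyl with the departing methoxide outside the ring. The only stereocentre, C5, is controlled by the (R) configuration of the chiral-pool triflate 10 and the inversion of the SN2 step, which should give (S); the ring closure should leave it alone because the far more acidic β-keto ester CH2 consumes the base and the product is held as its stabilised tricarbonyl enolate. The step needs O- rather than C-alkylation of the ambident β-keto acid and no deprotonation at the acyloxy-bearing carbon; the first is secured by having only one equivalent of base (carboxylate, no enolate) present while 10 is consumed, the second by the small excess of base and the low temperature of the cyclisation stage.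

Step 7
Reactants: 13 (S)-5-{[(tert-butyldimethylsilyl)oxy]methyl}-4-hydroxy-3-(13-methyltetradecanoyl)furan-2(5H)-one
Product: 14 (S)-4-hydroxy-5-(hydroxymethyl)-3-(13-methyltetradecanoyl)furan-2(5H)-one
Conditions: 48% aq HF, MeCN, 0 °C to rt
Reagents that add atoms: none
Why: Cleavage of the primary silyl ether by aqueous HF is compatible with the acid-stable, enolised acyltetronic acid and does not touch C5, so the (S) configuration set in step 6 should be carried into the target.

**Compound list**

1 | 13-methyltetradecanoic acid | CC(C)CCCCCCCCCCCC(=O)O | starting material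
2 | mono-benzyl malonate (3-(benzyloxy)-3-oxopropanoic acid) | OC(=O)CC(=O)OCc1ccccc1 | starting material
3 | 1-(13-methyltetradecanoyl)-1H-imidazole | CC(C)CCCCCCCCCCCC(=O)n1ccnc1 | intermediate
4 | 2-[(benzyloxy)carbonyl]-15-methyl-3-oxohexadecanoic acid (present as its magnesium chelate, C2 configurationally labile) | CC(C)CCCCCCCCCCCC(=O)C(C(=O)O)C(=O)OCc1ccccc1 | intermediate
5 | benzyl 15-methyl-3-oxohexadecanoate | CC(C)CCCCCCCCCCCC(=O)CC(=O)OCc1ccccc1 | intermediate
6 | 15-methyl-3-oxohexadecanoic acid | CC(C)CCCCCCCCCCCC(=O)CC(=O)O | intermediate
7 | methyl (R)-2,2-dimethyl-1,3-dioxolane-4-carboxylate | CC1(C)O[C@H](CO1)C(=O)OC | starting material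
8 | methyl (R)-2,3-dihydroxypropanoate | O[C@H](CO)C(=O)OC | intermediate
9 | methyl (R)-3-[(tert-butyldimethylsilyl)oxy]-2-hydroxypropanoate | O[C@H](CO[Si](C)(C)C(C)(C)C)C(=O)OC | intermediate
10 | methyl (R)-3-[(tert-butyldimethylsilyl)oxy]-2-{[(trifluoromethyl)sulfonyl]oxy}propanoate | O=S(=O)(O[C@H](CO[Si](C)(C)C(C)(C)C)C(=O)OC)C(F)(F)F | intermediate
11 | potassium 15-methyl-3-oxohexadecanoate | CC(C)CCCCCCCCCCCC(=O)CC(=O)[O-].[K+] | intermediate
12 | methyl (S)-3-[(tert-butyldimethylsilyl)oxy]-2-[(15-methyl-3-oxohexadecanoyl)oxy]propanoate | CC(C)CCCCCCCCCCCC(=O)CC(=O)O[C@@H](CO[Si](C)(C)C(C)(C)C)C(=O)OC | intermediate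
13 | (S)-5-{[(tert-butyldimethylsilyl)oxy]methyl}-4-hydroxy-3-(13-methyltetradecanoyl)furan-2(5H)-one | CC(C)CCCCCCCCCCCC(=O)C1=C(O)[C@H](CO[Si](C)(C)C(C)(C)C)OC1=O | intermediate
14 | (S)-4-hydroxy-5-(hydroxymethyl)-3-(13-methyltetradecanoyl)furan-2(5H)-one | CC(C)CCCCCCCCCCCC(=O)C1=C(O)[C@H](CO)OC1=O | target

**Step count and risks**

Total step count: 7. Longest linear sequence: 5 steps (steps 3, 4, 5, 6 and 7, from 7 to 14).

Steps most likely to fail:

1. Step 6. The ambident β-keto carboxylate may alkylate at carbon or shuffle protons in the first stage. In the second stage the base may cause β-elimination of the silyloxy group or epimerisation at the acyloxy-bearing carbon. The fallback separates ring formation from introduction of the acyl chain. It sets out from 10, which is displaced with CsOAc and 18-crown-6 in toluene at rt (SN2, inversion) to give methyl (S)-2-acetoxy-3-[(tert-butyldimethylsilyl)oxy]propanoate F1. Dieckmann cyclisation of the acetate with LiN(SiMe3)2 in THF at -78 °C should give (S)-5-{[(tert-butyldimethylsilyl)oxy]methyl}-4-hydroxyfuran-2(5H)-one F2. Acylation of F2 with acid 1 (DCC, DMAP, Et3N, CH2Cl2, rt) should pass through the 4-O-acyl tetronate (S)-2-{[(tert-butyldimethylsilyl)oxy]methyl}-5-oxo-2,5-dihydrofuran-3-yl 13-methyltetradecanoate F3, which is not isolated. DMAP-mediated O-to-C acyl migration of F3 in the same flask comes back to the route at 13.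

2. Step 5. The α-triflyloxy ester may decompose on isolation (hydrolysis, elimination toward the acrylate) or slowly lose configuration by ionisation. The fallback avoids any sulfonate. It sets out from 9, which is coupled directly with acid 6 under Mitsunobu conditions (PPh3, DIAD, THF, 0 °C). The activated alcohol is displaced by the carboxylate with inversion, and the fallback comes back to the route at 12. Ester 12 is then cyclised with KOt-Bu as in the second stage of step 6.

3. Step 2. The free β-keto acid may lose carbon dioxide during concentration or storage, leaving too little carboxylate for step 6. The fallback does without the β-keto acid and attaches the chain through an acylketene; it sets out from 1 and 9. Acid 1 is condensed with Meldrum's acid (DCC, DMAP, CH2Cl2, 0 °C to rt) to give 5-(1-hydroxy-13-methyltetradecylidene)-2,2-dimethyl-1,3-dioxane-4,6-dione F4. Alcohol 9 is inverted by Mitsunobu esterification with 4-nitrobenzoic acid (PPh3, DIAD, THF) to give methyl (S)-3-[(tert-butyldimethylsilyl)oxy]-2-[(4-nitrobenzoyl)oxy]propanoate F5. Methanolysis of F5 (K2CO3, MeOH, 0 °C) gives methyl (S)-3-[(tert-butyldimethylsilyl)oxy]-2-hydroxypropanoate F6. Heating F4 with F6 in toluene at 90 °C should release the acylketene, which is trapped by the hydroxyl with retention, and the fallback comes back to the route at 12. Ester 12 is then cyclised with KOt-Bu as in the second stage of step 6.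

**Further compounds**

F1 | step 6 | methyl (S)-2-acetoxy-3-[(tert-butyldimethylsilyl)oxy]propanoate | CC(=O)O[C@@H](CO[Si](C)(C)C(C)(C)C)C(=O)OC
F2 | step 6 | (S)-5-{[(tert-butyldimethylsilyl)oxy]methyl}-4-hydroxyfuran-2(5H)-one | OC1=CC(=O)O[C@H]1CO[Si](C)(C)C(C)(C)C
F3 | step 6 | (S)-2-{[(tert-butyldimethylsilyl)oxy]methyl}-5-oxo-2,5-dihydrofuran-3-yl 13-methyltetradecanoate | CC(C)CCCCCCCCCCCC(=O)OC1=CC(=O)O[C@H]1CO[Si](C)(C)C(C)(C)C
F0 | step 5 | none | none
F4 | step 2 | 5-(1-hydroxy-13-methyltetradecylidene)-2,2-dimethyl-1,3-dioxane-4,6-dione | CC(C)CCCCCCCCCCCC(O)=C1C(=O)OC(C)(C)OC1=O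
F5 | step 2 | methyl (S)-3-[(tert-butyldimethylsilyl)oxy]-2-[(4-nitrobenzoyl)oxy]propanoate | O=C(O[C@@H](CO[Si](C)(C)C(C)(C)C)C(=O)OC)c1ccc(cc1)[N+](=O)[O-]
F6 | step 2 | methyl (S)-3-[(tert-butyldimethylsilyl)oxy]-2-hydroxypropanoate | O[C@@H](CO[Si](C)(C)C(C)(C)C)C(=O)OC
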